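The numbers in the tables are simulated for substances that don't exist; noise was put on by code.

I was asked what the flask holds at 8.0 d and which option adds most target, and both answers turned on what had stopped the target from rising.

| setting | larch | ash | flask |
|---|---|---|---|
| starting material | 0.10 M | 0.10 M | 0.10 M |
| second substrate | 0.10 M | 0.10 M | 0.100 M |
| reagent | 0.050 M | 0.050 M | 0.0500 M |
| free catalyst | 0.17 mM | 0.17 mM | 0.17 mM |
| temperature | 80 °C | 65 °C | 80 °C |
| remark | the very flask that is asked about, followed so far | run made earlier |  |
| time |  |  | 8.0 d |

| run | time / h | target / % |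
|---|---|---|
| larch | 15.0 | 22.3 |
| larch | 25.0 | 22.4 |
| larch | 40.0 | 22.0 |
| larch | 60.0 | 22.1 |
| larch | 72.0 | 21.4 |
| larch | 120 | 22.0 |
| larch | 192 | 22.5 |
| ash | 30.0 | 14.9 |
| ash | 48.0 | 15.2 |
| ash | 96.0 | 15.1 |
| ash | 120 | 15.0 |
| ash | 144 | 15.7 |
| ash | 240 | 15.4 |
| ash | 360 | 15.1 |

(standard deviation of a reading: 0.3 percentage points)

- Tuesday's: at 8.0 d raise the temperature by 10 K, then wait 4.0 d
- Saturday's: at 8.0 d add free catalyst, 100% of the amount charged, then wait 4.0 d
- Wednesday's: at 8.0 d add reagent, 50.0% of the amount charged, then wait 4.0 d
- Monday's: at 8.0 d take out 90% of the target then present, then wait 4.0 d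
- Thursday's: change nothing and wait 4.0 d more

- target that was removed still counts
- additions bring no volume worth counting

- target, in percent of the starting material first charged, at 8.0 d
- which option adds most target ("none" when 2 percentage points or less is all one gets) (Tuesday's / Saturday's / Wednesday's / Monday's / Thursday's / none)
- target present, with what was taken out counted in, in percent of the starting material first charged, after Tuesday's
- target present, with what was taken out counted in, in percent of the starting material first charged, after Wednesday's

I read the two tables column against column. The larch run, which is this flask followed so far, stayed flat from its first reading at 15.0 h, with a mean of 22.1%. The ash run, at 65 °C, stayed flat from 30.0 h, with a mean of 15.2%. In amounts, the larch run held 0.0221 M of target against 0.050 M of reagent charged, so at one reagent per target, target did not account for 0.0279 M of reagent, and 0.10 M of second substrate had been charged.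

I therefore supposed that second substrate takes reagent along a parallel path and that reagent is the limiting reagent in both runs. Target made per reagent charged, which I called the reagent share, was then 44.2% in the larch run, higher than the 30.4% in the ash run.

So I put the flask at 22.1% now, and I expected Tuesday's to stay there, since it brings no reagent. Wednesday's adds 0.0250 M of reagent, which at the larch share makes 0.0111 M of target, so I reckoned 33.1% and chose Wednesday's.

The forecast read the plateau otherwise: “I therefore read it as an endothermic equilibrium”. It gave 22.1% now, 27% after Tuesday's and 27% after Wednesday's, and it chose Monday's. My figures differ from it after both options and in the choice.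

The flask gave 21.8% at 8.0 d, 21.8% after Tuesday's and 31.4% after Wednesday's, the best option. The steps were these:

    starting material + free catalyst ⇌ catalyst intermediate A (K = 22.0 L mol⁻¹, k = 57.7 L mol⁻¹ min⁻¹, Ea = 50.0 kJ mol⁻¹, ΔH = 37.0 kJ mol⁻¹)
    reagent + catalyst intermediate A → free catalyst + target (k = 57.3 L mol⁻¹ min⁻¹, Ea = 71.0 kJ mol⁻¹)
    second substrate + free catalyst ⇌ catalyst intermediate B (K = 12.9 L mol⁻¹, k = 27.1 L mol⁻¹ min⁻¹, Ea = 50.0 kJ mol⁻¹, ΔH = 0 kJ mol⁻¹)
    reagent + catalyst intermediate B → free catalyst + second product (k = 513 L mol⁻¹ min⁻¹, Ea = 43.0 kJ mol⁻¹)
    (constants at 80 °C)

At 192 h the flask held 0% of its charged reagent free, beside 0.0282 M of second product. The reagent share, read as 44.2% from the larch run, came to 43.6% on the flask's own figures at 8.0 d, and the reagent added in Wednesday's gave 38.4%, less than that. The neighbour flask with 0.25 M of starting material kept 0% of its reagent and reached target at 13.0% of its own starting material, a reagent share of 65.0%.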